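**Plan**

- Numbering follows the benzofuran skeleton: O1, C2 (aryl), C3 (methyl), C3a (allyl), C4, C5 (OMe), C6 (C=O), C7, C7a. Ring A is the tetrahydrofuran, ring B the cyclohexenone.
- Retrosynthesis: ring B is opened at C3a–C4. This σ-bond terminates the array C3a–C7a=C7–C6(O)–C5=C4, which becomes an oxy-hexatriene once C3a is enolised toward C7a, so the cut is a retro-6π electrocyclisation. The resulting dienone is then cut at C6–C5 (acyl substitution) and C7a–C7 (lactone acylation), the lactone at C3a–allyl, and ring A at C2–C3 (crotylboration).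
- Forward: C2–C3 by crotylboration, ring A by oxidative lactonisation, allyl at C3a, a two-carbon amide at C7a, 2-methoxyvinyl at C6, ring B by electrocyclisation of the trienolate, then release of the C6 ketone.
- Stereochemistry: C2 and C3 come from the catalyst-controlled anti crotylboration. C3a comes from ring closure on the face anti to the C3 methyl. C5 is set by base equilibration to the equatorial methoxy epimer.

Key step: step 8

Assumption 1: (R)-3,3′-bis(2,4,6-triisopropylphenyl)-1,1′-binaphthyl-2,2′-diyl hydrogen phosphate is taken to direct the crotyl group to the Re face of the aryl aldehyde; should the sense be opposite, the (S)-enantiomer of this acid would be used.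

Assumption 2: 11 equilibrates with its five-membered hemiketal and is drawn open-chain; 12 and 15 are drawn as E isomers, and neither this alkene geometry nor the configuration at the allyl-bearing ring carbon matters, because both are erased when the trienolate forms.

**Route**

Step 1
Reactants: 1 3,4,5-trimethoxybenzaldehyde; 2 (E)-crotylboronic acid pinacol ester
Product: 3 (1R,2R)-2-methyl-1-(3,4,5-trimethoxyphenyl)but-3-en-1-ol
Conditions: (R)-3,3′-bis(2,4,6-triisopropylphenyl)-1,1′-binaphthyl-2,2′-diyl hydrogen phosphate (5 mol %), toluene, −30 °C; aqueous work-up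
Reagents that add atoms: none
Why: Chiral-phosphoric-acid-catalysed crotylboration through a closed chair transition state, in which the (E)-crotyl geometry gives the anti relationship and the acid, hydrogen-bonded to the boronate oxygen and the formyl hydrogen, exposes the aldehyde Re face, so both centres should be set as (1R,2R).

Step 2
Reactants: 3 (1R,2R)-2-methyl-1-(3,4,5-trimethoxyphenyl)but-3-en-1-ol
Product: 4 (1R,2R)-2-methyl-1-(3,4,5-trimethoxyphenyl)butane-1,4-diol
Conditions: 9-borabicyclo[3.3.1]nonane (2.2 equiv), THF, 0 °C to rt; then NaOH, H2O2, 0 °C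
Reagents that add atoms: hydrogen peroxide, OO
Why: Anti-Markovnikov hydroboration–oxidation of the terminal alkene with a bulky borane places the hydroxyl on the terminal carbon, and no stereocentre is made or touched.

Step 3
Reactants: 4 (1R,2R)-2-methyl-1-(3,4,5-trimethoxyphenyl)butane-1,4-diol
Product: 5 (4R,5R)-4-methyl-5-(3,4,5-trimethoxyphenyl)oxolan-2-one
Conditions: 2,2,6,6-tetramethylpiperidin-1-oxyl (10 mol %), PhI(OAc)2 (2.5 equiv), CH2Cl2, rt
Reagents that add atoms: none
Why: Oxidative lactonisation, in which the oxoammonium oxidant takes the primary alcohol selectively, the hydroxy aldehyde closes onto the benzylic hydroxyl and the lactol is oxidised on to the γ-lactone, closing ring A without touching C4 or C5.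

Step 4
Reactants: 5 (4R,5R)-4-methyl-5-(3,4,5-trimethoxyphenyl)oxolan-2-one; 6 allyl bromide
Product: 8 (3R,4R,5R)-4-methyl-3-(prop-2-en-1-yl)-5-(3,4,5-trimethoxyphenyl)oxolan-2-one, via lithium enolate of the lactone 7 (not isolated)
Conditions: LiN(SiMe3)2 (1.05 equiv), THF, −78 °C; then 6, −78 to −40 °C
Reagents that add atoms: none
Why: Enolate alkylation of a β-substituted γ-butyrolactone, in which allyl bromide approaches anti to the neighbouring C4 methyl to give the 3,4-trans product (3R); this centre is flattened again in step 8, so its purity is not critical.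

Step 5
Reactants: 8 (3R,4R,5R)-4-methyl-3-(prop-2-en-1-yl)-5-(3,4,5-trimethoxyphenyl)oxolan-2-one; 9 N-methoxy-N-methylacetamide
Product: 11 (4R,5R,6R)-6-hydroxy-N-methoxy-N,5-dimethyl-3-oxo-4-(prop-2-en-1-yl)-6-(3,4,5-trimethoxyphenyl)hexanamide, via lithium enolate of the amide 10 (not isolated)
Conditions: 9 (2.5 equiv), LiN(i-Pr)2 (2.5 equiv), THF, −78 °C; then 8, −78 to −30 °C; aq. NH4Cl
Reagents that add atoms: none
Why: Claisen-type acylation of an amide enolate by the lactone carbonyl, in which the lithium lactolate formed at low temperature resists a second addition and gives the β-keto amide (with its hemiketal) on work-up, leaving the three stereocentres unchanged.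

Step 6
Reactants: 11 (4R,5R,6R)-6-hydroxy-N-methoxy-N,5-dimethyl-3-oxo-4-(prop-2-en-1-yl)-6-(3,4,5-trimethoxyphenyl)hexanamide
Product: 12 (2E)-N-methoxy-N-methyl-2-[(3R,4R,5R)-4-methyl-3-(prop-2-en-1-yl)-5-(3,4,5-trimethoxyphenyl)oxolan-2-ylidene]acetamide
Conditions: CF3CO2H (0.2 equiv), 4 Å molecular sieves, CH2Cl2, 0 °C to rt
Reagents that add atoms: none
Why: Acid-catalysed cyclodehydration of a δ-hydroxy β-keto amide, in which the hemiketal ionises to the oxocarbenium ion and loses the proton between the two carbonyl-derived carbons to give the exocyclic enol ether conjugated with the amide (a vinylogous carbamate), expected mainly as the E isomer.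

Step 7
Reactants: 12 (2E)-N-methoxy-N-methyl-2-[(3R,4R,5R)-4-methyl-3-(prop-2-en-1-yl)-5-(3,4,5-trimethoxyphenyl)oxolan-2-ylidene]acetamide; 13 methyl vinyl ether
Product: 15 (1E)-3-methoxy-1-[(3R,4R,5R)-4-methyl-3-(prop-2-en-1-yl)-5-(3,4,5-trimethoxyphenyl)oxolan-2-ylidene]but-3-en-2-one, via 1-methoxyvinyllithium 14 (not isolated)
Conditions: 13 (3 equiv), t-BuLi (2.5 equiv), THF, −78 to 0 °C; then 12, −78 °C; cold aq. NH4Cl
Reagents that add atoms: none
Why: Weinreb ketone synthesis, in which the α-lithiated enol ether adds once to the N-methoxy-N-methylamide because the chelated tetrahedral adduct survives until the quench, which then releases the cross-conjugated 2-methoxy dienone.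

Step 8
Reactants: 15 (1E)-3-methoxy-1-[(3R,4R,5R)-4-methyl-3-(prop-2-en-1-yl)-5-(3,4,5-trimethoxyphenyl)oxolan-2-ylidene]but-3-en-2-one
Product: 18 (2R,3R,3aR)-3a-allyl-6-(tert-butyldimethylsilyloxy)-5-methoxy-3-methyl-2-(3,4,5-trimethoxyphenyl)-2,3,3a,4-tetrahydro-1-benzofuran, via potassium trienolate 16 (not isolated), via cyclised potassium enolate 17 (not isolated)
Conditions: KN(SiMe3)2 (0.95 equiv), THF (0.01 M), −78 to 0 °C; then t-BuMe2SiCl (1.2 equiv), −78 °C to rt; filtration through basic alumina
Reagents that add atoms: tert-butyldimethylsilyl chloride, CC(C)(C)[Si](C)(C)Cl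
Why: The base removes the γ-proton at the allyl-bearing ring carbon, the only enolisable C–H of the dienone, to give the 3-oxido hexatriene C3a=C7a–C7=C6(O−)–C5=C4; this should close by thermal disrotatory 6π electrocyclisation (equally a 6-endo attack of the extended-enolate γ-carbon on the terminal CH2), forming C3a–C4 and ring B, and the resulting C5=C6 enolate is silylated on oxygen. The closest known reaction type is the 6π closure of 3-silyloxy hexatrienes and of trienolates generated from dienones. The oxyanion is chosen over the neutral silyloxy triene because the allyl CH2 sits on the inside of the fully substituted terminus, where heating would invite a 1,7-hydrogen shift to C4, whereas the anion is expected to close at or below 0 °C. The new quaternary centre C3a is set by torquoselectivity: C4 bonds to the ring face anti to the adjacent C3 methyl, as in alkylations of β-substituted butyrolactone enolates (step 4), which leaves allyl cis to methyl. The closure needs C7a and C5 cis on the C6=C7 bond; the small deficit of base leaves free ketone as a proton shuttle, so that the enolate geometries interconvert and only the U-shaped form is drained irreversibly.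

Step 9
Reactants: 18 (2R,3R,3aR)-3a-allyl-6-(tert-butyldimethylsilyloxy)-5-methoxy-3-methyl-2-(3,4,5-trimethoxyphenyl)-2,3,3a,4-tetrahydro-1-benzofuran
Product: 20 (2R,3R,3aR,5R)-5-methoxy-3-methyl-3a-(prop-2-en-1-yl)-2-(3,4,5-trimethoxyphenyl)-3,3a,4,5-tetrahydro-1-benzofuran-6(2H)-one, via C5 epimer of the ketone 19 (not isolated)
Conditions: Bu4NF, AcOH, THF, 0 °C; aqueous work-up; then 1,8-diazabicyclo[5.4.0]undec-7-ene (0.2 equiv), CH2Cl2, rt
Reagents that add atoms: none
Why: Silyl enol ether cleavage by fluoride with protonation at C5, followed by amidine-base enolisation that should equilibrate C5 to the epimer whose methoxy group is equatorial and trans to the axial C3a allyl group (5R), the other three centres being non-enolisable.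

**Compound list**

1 | 3,4,5-trimethoxybenzaldehyde | COc1cc(C=O)cc(OC)c1OC | starting material
2 | (E)-crotylboronic acid pinacol ester | C/C=C/CB1OC(C)(C)C(C)(C)O1 | starting material
3 | (1R,2R)-2-methyl-1-(3,4,5-trimethoxyphenyl)but-3-en-1-ol | O[C@@H](c1cc(OC)c(OC)c(OC)c1)[C@@H](C=C)C | intermediate
4 | (1R,2R)-2-methyl-1-(3,4,5-trimethoxyphenyl)butane-1,4-diol | O[C@@H](c1cc(OC)c(OC)c(OC)c1)[C@@H](CCO)C | intermediate
5 | (4R,5R)-4-methyl-5-(3,4,5-trimethoxyphenyl)oxolan-2-one | O=C1C[C@@H](C)[C@H](c2cc(OC)c(OC)c(OC)c2)O1 | intermediate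
6 | allyl bromide | C=CCBr | starting material
7 | lithium (4R,5R)-4-methyl-5-(3,4,5-trimethoxyphenyl)-4,5-dihydrofuran-2-olate (lithium enolate of 5) | [Li+].[O-]C1=C[C@@H](C)[C@H](c2cc(OC)c(OC)c(OC)c2)O1 | intermediate (not isolated)
8 | (3R,4R,5R)-4-methyl-3-(prop-2-en-1-yl)-5-(3,4,5-trimethoxyphenyl)oxolan-2-one | C=CC[C@H]1C(=O)O[C@@H](c2cc(OC)c(OC)c(OC)c2)[C@@H]1C | intermediate
9 | N-methoxy-N-methylacetamide | CC(=O)N(C)OC | starting material
10 | lithium 1-[methoxy(methyl)amino]ethen-1-olate (lithium enolate of 9) | [Li+].[O-]C(=C)N(C)OC | intermediate (not isolated)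
11 | (4R,5R,6R)-6-hydroxy-N-methoxy-N,5-dimethyl-3-oxo-4-(prop-2-en-1-yl)-6-(3,4,5-trimethoxyphenyl)hexanamide | C=CC[C@@H](C(=O)CC(=O)N(C)OC)[C@@H](C)[C@@H](O)c1cc(OC)c(OC)c(OC)c1 | intermediate
12 | (2E)-N-methoxy-N-methyl-2-[(3R,4R,5R)-4-methyl-3-(prop-2-en-1-yl)-5-(3,4,5-trimethoxyphenyl)oxolan-2-ylidene]acetamide | C=CC[C@H]1/C(=C\C(=O)N(C)OC)O[C@@H](c2cc(OC)c(OC)c(OC)c2)[C@@H]1C | intermediate
13 | methyl vinyl ether | C=COC | starting material
14 | 1-methoxyvinyllithium | [Li]C(=C)OC | intermediate (not isolated)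
15 | (1E)-3-methoxy-1-[(3R,4R,5R)-4-methyl-3-(prop-2-en-1-yl)-5-(3,4,5-trimethoxyphenyl)oxolan-2-ylidene]but-3-en-2-one | C=CC[C@H]1/C(=C\C(=O)C(=C)OC)O[C@@H](c2cc(OC)c(OC)c(OC)c2)[C@@H]1C | intermediate
16 | potassium (1E)-3-methoxy-1-[(4R,5R)-4-methyl-3-(prop-2-en-1-yl)-5-(3,4,5-trimethoxyphenyl)-4,5-dihydrofuran-2-yl]buta-1,3-dien-2-olate | C=CCC1=C(/C=C(/[O-])C(=C)OC)O[C@@H](c2cc(OC)c(OC)c(OC)c2)[C@@H]1C.[K+] | intermediate (not isolated)
17 | potassium (2R,3R,3aR)-5-methoxy-3-methyl-3a-(prop-2-en-1-yl)-2-(3,4,5-trimethoxyphenyl)-2,3,3a,4-tetrahydro-1-benzofuran-6-olate | C=CC[C@]12CC(OC)=C([O-])C=C1O[C@@H](c1cc(OC)c(OC)c(OC)c1)[C@@H]2C.[K+] | intermediate (not isolated)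
18 | (2R,3R,3aR)-3a-allyl-6-(tert-butyldimethylsilyloxy)-5-methoxy-3-methyl-2-(3,4,5-trimethoxyphenyl)-2,3,3a,4-tetrahydro-1-benzofuran | C=CC[C@]12CC(OC)=C(O[Si](C)(C)C(C)(C)C)C=C1O[C@@H](c1cc(OC)c(OC)c(OC)c1)[C@@H]2C | intermediate
19 | (2R,3R,3aR,5S)-5-methoxy-3-methyl-3a-(prop-2-en-1-yl)-2-(3,4,5-trimethoxyphenyl)-3,3a,4,5-tetrahydro-1-benzofuran-6(2H)-one | C=CC[C@]12C[C@H](OC)C(=O)C=C1O[C@@H](c1cc(OC)c(OC)c(OC)c1)[C@@H]2C | intermediate (not isolated)
20 | (2R,3R,3aR,5R)-5-methoxy-3-methyl-3a-(prop-2-en-1-yl)-2-(3,4,5-trimethoxyphenyl)-3,3a,4,5-tetrahydro-1-benzofuran-6(2H)-one | C=CC[C@]12C[C@@H](OC)C(=O)C=C1O[C@@H](c1cc(OC)c(OC)c(OC)c1)[C@@H]2C | target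

**Step count**

Total: 9 steps. Longest linear sequence: 9 steps, from 1.

**Steps most likely to fail**

Step 8. The trienolate may stay in the geometry whose oxygen, not C5, lies cis to C7a and so never reach the closing conformation. It may also transfer a hydrogen from the allyl CH2 to C4 if it has to be warmed, or add to a second molecule instead of closing.

The fallback sets out from 8 and rejoins the route at 20. It reverses the order of bond formation: C3a–C4 is made first by an intermolecular Michael addition, and ring B is then closed at C7–C7a by carbonyl chemistry.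
- Acid-catalysed loss of methanol from commercial 3,3-dimethoxybutan-2-one (the mono-ketal of butane-2,3-dione; 4-MeC6H4SO3H cat., distillation) gives 3-methoxybut-3-en-2-one F1.
- Deprotonation of 8 with LiN(SiMe3)2 (THF, −78 °C) and addition of F1 should give the keto lactone F2. The new chain enters anti to the C4 methyl, so allyl lies cis to methyl.
- KOt-Bu in t-BuOH/THF then lets the methyl-ketone enolate attack the lactone carbonyl in an intramolecular Claisen-type addition, giving the bicyclic hemiketal F3.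
- F3 loses water by E1cB elimination to the vinylogous ester. The same base equilibrates C5, so the product is 20.

Step 5. The strongly basic amide enolate may enolise the α-branched lactone instead of adding to it, or the addition may revert on warming, so that 8 is recovered.

The fallback sets out from 8 and rejoins the route at 12. It builds the vinylogous carbamate by an oxa-Michael ring closure instead of a lactone acylation.
- i-Bu2AlH (CH2Cl2, −78 °C) reduces 8 to the lactol F4.
- Ohira–Bestmann homologation (dimethyl (1-diazo-2-oxopropyl)phosphonate, K2CO3, MeOH) converts its open hydroxy aldehyde form into the hydroxy alkyne F5.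
- Et3SiCl/imidazole gives the silyl ether F6.
- n-BuLi followed by N-methoxy-N-methylcarbamoyl chloride acylates the acetylide to the alkynyl amide F7.
- Bu4NF removes the silyl group, and the liberated alkoxide adds to the 2-alkynamide in a 5-exo-dig oxa-Michael cyclisation, giving 12.

Step 7. The vinyllithium may act as a base at the γ-position (the allyl-bearing ring carbon) instead of adding to the weakly electrophilic vinylogous carbamate amide. The 2-methoxyvinyl group may also be hydrolysed during the quench.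

The fallback sets out from 8 and rejoins the route at 15. It avoids the organolithium by carrying the methoxyvinyl group in masked form.
- The lithium enolate of 3,3-dimethoxybutan-2-one (LiN(i-Pr)2, THF, −78 °C) adds to 8 as in step 5, giving the hydroxy diketone ketal F8.
- CF3CO2H (cat.) cyclodehydrates it to the ylidene ketone ketal F9.
- Me3SiOSO2CF3/i-Pr2NEt (CH2Cl2, −20 °C) then removes methanol from the ketal, and aqueous NaHCO3 work-up returns the dienone 15.

**Further compounds**

F1 | step 8 | 3-methoxybut-3-en-2-one | CC(=O)C(=C)OC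
F2 | step 8 | (3R,4R,5R)-3-(2-methoxy-3-oxobutyl)-4-methyl-3-(prop-2-en-1-yl)-5-(3,4,5-trimethoxyphenyl)oxolan-2-one (both epimers at the methoxy carbon) | C=CC[C@]1(CC(OC)C(C)=O)C(=O)O[C@@H](c2cc(OC)c(OC)c(OC)c2)[C@@H]1C
F3 | step 8 | (2R,3R,3aR)-7a-hydroxy-5-methoxy-3-methyl-3a-(prop-2-en-1-yl)-2-(3,4,5-trimethoxyphenyl)hexahydro-1-benzofuran-6(2H)-one | C=CC[C@]12CC(OC)C(=O)CC1(O)O[C@@H](c1cc(OC)c(OC)c(OC)c1)[C@@H]2C
F4 | step 5 | (3R,4R,5R)-4-methyl-3-(prop-2-en-1-yl)-5-(3,4,5-trimethoxyphenyl)oxolan-2-ol | C=CC[C@H]1C(O)O[C@@H](c2cc(OC)c(OC)c(OC)c2)[C@@H]1C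
F5 | step 5 | (1R,2R,3R)-2-methyl-3-(prop-2-en-1-yl)-1-(3,4,5-trimethoxyphenyl)pent-4-yn-1-ol | C=CC[C@@H](C#C)[C@@H](C)[C@@H](O)c1cc(OC)c(OC)c(OC)c1
F6 | step 5 | triethyl{[(1R,2R,3R)-2-methyl-3-(prop-2-en-1-yl)-1-(3,4,5-trimethoxyphenyl)pent-4-yn-1-yl]oxy}silane | C=CC[C@@H](C#C)[C@@H](C)[C@@H](O[Si](CC)(CC)CC)c1cc(OC)c(OC)c(OC)c1
F7 | step 5 | (4R,5R,6R)-N-methoxy-N,5-dimethyl-4-(prop-2-en-1-yl)-6-[(triethylsilyl)oxy]-6-(3,4,5-trimethoxyphenyl)hex-2-ynamide | C=CC[C@@H](C#CC(=O)N(C)OC)[C@@H](C)[C@@H](O[Si](CC)(CC)CC)c1cc(OC)c(OC)c(OC)c1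
F8 | step 7 | (6R,7R,8R)-8-hydroxy-2,2-dimethoxy-7-methyl-6-(prop-2-en-1-yl)-8-(3,4,5-trimethoxyphenyl)octane-3,5-dione | C=CC[C@@H](C(=O)CC(=O)C(C)(OC)OC)[C@@H](C)[C@@H](O)c1cc(OC)c(OC)c(OC)c1
F9 | step 7 | (1E)-3,3-dimethoxy-1-[(3R,4R,5R)-4-methyl-3-(prop-2-en-1-yl)-5-(3,4,5-trimethoxyphenyl)oxolan-2-ylidene]butan-2-one | C=CC[C@H]1/C(=C\C(=O)C(C)(OC)OC)O[C@@H](c2cc(OC)c(OC)c(OC)c2)[C@@H]1C
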